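## Retrosynthetic overview

- **Locants:** the spiroketal is numbered O1–C2–C3–C4–C5(spiro)–O6–C7–C8–C9. Ring A is O1 and C2–C5; ring B is C5, O6 and C7–C9. The chain C1'–C6' runs from C2 to C3 of the phthalide.
- **Enabling feature:** ring A has the atom sequence of a furan. Its two α-carbons are the carbinol carbon C2 and the ketal carbon C5, and O6 sits on C7, four atoms from C5. A 2-(3-hydroxybutyl)furan is therefore the whole C8 spiroketal unit, short of one C–C and one C–O bond.
- **Key disconnection:** C1'–C2 and O6–C5 are cut together. This leads back to an (E)-alkenyl iodide that carries the phthalide and to (S)-4-(furan-2-yl)butan-2-ol. The forward reaction is a palladium-catalysed dearomative alkenylation/spiroketalisation, and diimide then saturates the two remaining C=C bonds.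
- **Building blocks:** the alkenyl iodide comes from 3,5-dimethoxybenzaldehyde by bromination, catalytic asymmetric alkylation (sets C3), carboxylative lactonisation, ozonolysis and Takai olefination. The furan alcohol comes from an enzymatic ketone reduction (sets C7).
- **Ring order:** the benzene ring and the furan (ring A) are bought, the lactone ring is closed in step 3 and ring B in step 7. Five-membered spiroketals have little thermodynamic bias, so C5 is set kinetically (relayed from C2) and no acidic step follows.

Key step: step 7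

Assumption: the senses of induction given for the chiral ligands of steps 2 and 7 are taken from their behaviour on the parent substrates (benzaldehyde, 2,3-dihydrofuran); if either is reversed on the real substrate, the antipodal ligand is used with no other change.

## Route

Step 1
Reactants: 1 3,5-dimethoxybenzaldehyde
Product: 2 2-bromo-3,5-dimethoxybenzaldehyde
Conditions: NBS, MeCN, 0 °C to rt
Reagents that add atoms: N-bromosuccinimide, O=C1CCC(=O)N1Br
Why: Electrophilic aromatic bromination: the position ortho to the formyl group is para to one methoxy group and ortho to the other and is less crowded than the carbon between the two methoxy groups, so NBS should stop at this monobromide.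

Step 2
Reactants: 2 2-bromo-3,5-dimethoxybenzaldehyde; 3 6-bromohex-1-ene
Product: 6 (1R)-1-(2-bromo-3,5-dimethoxyphenyl)hept-6-en-1-ol, via hex-5-enylmagnesium bromide 4 (not isolated), via hex-5-enyltitanium triisopropoxide 5 (not isolated)
Conditions: 3, Mg, THF, rt; added to Ti(OiPr)4 (excess), CH2Cl2, −78 °C; (R)-H8-BINOL (10 mol %), 2, 0 °C; H2O work-up
Reagents that add atoms: none
Why: Titanium-BINOLate-catalysed asymmetric alkylation of an aromatic aldehyde by an alkyltitanium triisopropoxide made from the Grignard reagent: the (R)-ligand should direct the alkyl group to the Re face of the formyl group and so set the (R)-carbinol centre that becomes C3 of the phthalide, while the excess of Ti(OiPr)4 suppresses the uncatalysed Grignard addition.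

Step 3
Reactants: 6 (1R)-1-(2-bromo-3,5-dimethoxyphenyl)hept-6-en-1-ol
Product: 9 (3R)-3-(hex-5-en-1-yl)-5,7-dimethoxy-2-benzofuran-1(3H)-one, via dilithiated aryl alkoxide 7 (not isolated), via hydroxy acid 8 (not isolated)
Conditions: n-BuLi (2.2 equiv), THF, −78 °C; CO2 (g); 2 M HCl, rt
Reagents that add atoms: carbon dioxide, O=C=O
Why: Bromine–lithium exchange on the lithium alkoxide, carboxylation of the aryllithium and acid-induced lactonisation of the γ-hydroxy acid close the phthalide ring without touching any bond at the stereocentre, whose methoxy groups stand meta and so do not favour benzylic ionisation.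

Step 4
Reactants: 9 (3R)-3-(hex-5-en-1-yl)-5,7-dimethoxy-2-benzofuran-1(3H)-one
Product: 11 5-[(1R)-4,6-dimethoxy-3-oxo-1,3-dihydro-2-benzofuran-1-yl]pentanal, via secondary ozonide 10 (not isolated)
Conditions: O3, CH2Cl2, −78 °C; PPh3, −78 °C to rt
Reagents that add atoms: ozone, [O-][O+]=O
Why: Ozonolysis with reductive work-up: the terminal alkene reacts much faster than the arene, which the lactone carbonyl deactivates, and the neutral phosphine work-up leaves the lactone and C3 untouched.

Step 5
Reactants: 11 5-[(1R)-4,6-dimethoxy-3-oxo-1,3-dihydro-2-benzofuran-1-yl]pentanal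
Product: 12 (3R)-3-[(5E)-6-iodohex-5-en-1-yl]-5,7-dimethoxy-2-benzofuran-1(3H)-one
Conditions: CrCl2, CHI3, THF, 0 °C to rt
Reagents that add atoms: iodoform, IC(I)I
Why: Takai olefination: the geminal dichromium reagent from CHI3 adds only to the aldehyde (lactones are inert) and eliminates to the (E)-alkenyl iodide; any (Z)-isomer is harmless because this double bond is saturated in step 8.

Step 6
Reactants: 13 4-(furan-2-yl)butan-2-one
Product: 14 (2S)-4-(furan-2-yl)butan-2-ol
Conditions: alcohol dehydrogenase ADH-A (Rhodococcus ruber), NAD+ (cat.), i-PrOH, phosphate buffer pH 7.5, 30 °C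
Reagents that add atoms: none
Why: Biocatalytic ketone reduction with a Prelog-selective alcohol dehydrogenase: hydride from NADH goes to the Re face of the methyl ketone and sets the (S)-carbinol centre (the future C7), with propan-2-ol recycling the cofactor and the furan inert at neutral pH.

Step 7
Reactants: 12 (3R)-3-[(5E)-6-iodohex-5-en-1-yl]-5,7-dimethoxy-2-benzofuran-1(3H)-one; 14 (2S)-4-(furan-2-yl)butan-2-ol (excess)
Product: 16 (3R)-5,7-dimethoxy-3-{(5E)-6-[(2S,5R,7S)-7-methyl-1,6-dioxaspiro[4.4]non-3-en-2-yl]hex-5-en-1-yl}-2-benzofuran-1(3H)-one, via allylpalladium cation 15 (not isolated)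
Conditions: Pd2(dba)3 (5 mol %), (S)-t-Bu-PHOX (12 mol %), Ag3PO4 (1.5 equiv), 14 (4 equiv), 4 Å MS, THF, 45 °C, dark
Reagents that add atoms: none
Why: Proposed new method: oxidative addition of 12 to zerovalent palladium and iodide abstraction by silver should give a cationic alkenylpalladium that adds syn across the unsubstituted C2=C3 bond of the furan of 14 (carbon to the free α-carbon C2, palladium to C3), and the oxygen-stabilised allylpalladium cation 15 (C3–C4–C5) is then captured at C5 by the side-chain hydroxyl while Ag3PO4 takes up the proton. The closest known reaction types are the Heck insertion/Tsuji–Trost capture cascades of 1,3-dienes, the intramolecular dearomative alkoxy-arylation of furans and the asymmetric intermolecular Heck reaction of 2,3-dihydrofuran under P,N ligands; new are the intermolecular insertion of a simple 2-alkylfuran and the spiroketal outcome. Ring B is closed by a 5-exo-trig attack of O6 on the allyl terminus C5, and ring A is the furan ring itself, left as a 2,5-dihydrofuran. C2 is set by the ligand, which selects the furan face that is carbopalladated, and C5 is relayed from C2 because the hydroxyl attacks the allyl unit on the face opposite to palladium and hence opposite to the alkenyl group (O6 trans to C1'), an outcome that an anti-oxypalladation/reductive elimination sequence would give as well; C7 and C3 are spectators. Regioselectivity rests on the single unsubstituted α-position of the furan and on the known preference of alkoxy-substituted allylpalladium units for attack at the oxygen-bearing terminus, reinforced by the four-atom tether. Rearomatisation is held back because the C2 hydrogen lies anti to palladium (no syn β-hydride elimination) and because only an insoluble weak base and no acid is present, which also keeps the kinetically formed spiro centre from equilibrating.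

Step 8
Reactants: 16 (3R)-5,7-dimethoxy-3-{(5E)-6-[(2S,5R,7S)-7-methyl-1,6-dioxaspiro[4.4]non-3-en-2-yl]hex-5-en-1-yl}-2-benzofuran-1(3H)-one
Product: 17 (3R)-5,7-dimethoxy-3-{6-[(2S,5R,7S)-7-methyl-1,6-dioxaspiro[4.4]nonan-2-yl]hexyl}-2-benzofuran-1(3H)-one
Conditions: 2-nitrobenzenesulfonohydrazide (NBSH, excess), Et3N, CH2Cl2, rt
Reagents that add atoms: none
Why: Diimide reduction: concerted syn transfer of two hydrogens to each of the two 1,2-disubstituted C=C bonds needs no acid, metal hydride or metal surface, so ketal ionisation at C5, hydrogenolysis of the doubly allylic C2–O1 bond and double-bond migration are all avoided and C2, C5, C7 and C3 are kept.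

## Compound list

1 | 3,5-dimethoxybenzaldehyde | COc1cc(C=O)cc(OC)c1 | starting material
2 | 2-bromo-3,5-dimethoxybenzaldehyde | COc1cc(C=O)c(Br)c(OC)c1 | intermediate
3 | 6-bromohex-1-ene | C=CCCCCBr | starting material
4 | hex-5-enylmagnesium bromide | C=CCCCC[Mg]Br | intermediate
5 | hex-5-enyltitanium triisopropoxide | C=CCCCC[Ti](OC(C)C)(OC(C)C)OC(C)C | intermediate
6 | (1R)-1-(2-bromo-3,5-dimethoxyphenyl)hept-6-en-1-ol | COc1cc(OC)c(Br)c(c1)[C@@H](CCCCC=C)O | intermediate
7 | lithium (1R)-1-(2-lithio-3,5-dimethoxyphenyl)hept-6-en-1-olate | COc1cc(OC)c([Li])c(c1)[C@@H](CCCCC=C)O[Li] | intermediate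
8 | 2-[(1R)-1-hydroxyhept-6-en-1-yl]-4,6-dimethoxybenzoic acid | COc1cc(OC)c(C(=O)O)c(c1)[C@@H](CCCCC=C)O | intermediate
9 | (3R)-3-(hex-5-en-1-yl)-5,7-dimethoxy-2-benzofuran-1(3H)-one | COc1cc(OC)c2c(c1)[C@@H](CCCCC=C)OC2=O | intermediate
10 | (3R)-5,7-dimethoxy-3-[4-(1,2,4-trioxolan-3-yl)butyl]-2-benzofuran-1(3H)-one (secondary ozonide, both configurations at the trioxolane carbon) | COc1cc(OC)c2c(c1)[C@@H](CCCCC1OCOO1)OC2=O | intermediate
11 | 5-[(1R)-4,6-dimethoxy-3-oxo-1,3-dihydro-2-benzofuran-1-yl]pentanal | COc1cc(OC)c2c(c1)[C@@H](CCCCC=O)OC2=O | intermediate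
12 | (3R)-3-[(5E)-6-iodohex-5-en-1-yl]-5,7-dimethoxy-2-benzofuran-1(3H)-one | COc1cc(OC)c2c(c1)[C@@H](CCCC/C=C/I)OC2=O | intermediate
13 | 4-(furan-2-yl)butan-2-one | CC(=O)CCc1ccco1 | starting material
14 | (2S)-4-(furan-2-yl)butan-2-ol | C[C@H](O)CCc1ccco1 | intermediate
15 | allylpalladium cation from syn addition of alkenyl and palladium to C2 and C3 of the furan (drawn as the σ-form at C3, PHOX ligand omitted) | COc1cc(OC)c2c(c1)[C@@H](CCCC/C=C/[C@H]1[C@@H]([Pd+])C=C(CC[C@H](C)O)O1)OC2=O | intermediate
16 | (3R)-5,7-dimethoxy-3-{(5E)-6-[(2S,5R,7S)-7-methyl-1,6-dioxaspiro[4.4]non-3-en-2-yl]hex-5-en-1-yl}-2-benzofuran-1(3H)-one | COc1cc(OC)c2c(c1)[C@@H](CCCC/C=C/[C@H]1C=C[C@@]3(CC[C@H](C)O3)O1)OC2=O | intermediate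
17 | (3R)-5,7-dimethoxy-3-{6-[(2S,5R,7S)-7-methyl-1,6-dioxaspiro[4.4]nonan-2-yl]hexyl}-2-benzofuran-1(3H)-one | COc1cc(OC)c2c(c1)[C@@H](CCCCCC[C@H]1CC[C@@]3(CC[C@H](C)O3)O1)OC2=O | target

## Step count and risks

Total step count: 8. Longest linear sequence: 7 (steps 1–5, 7, 8).

**1. Step 7 (new method).**
- What may go wrong: the cationic alkenylpalladium may insert too slowly into the aromatic furan. The allyl intermediate may lose the C2 proton and rearomatise, also after reversible ionisation of the product ketal by zerovalent palladium. The facial selectivity of the insertion may be poor.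
- Fallback: it uses known chemistry, sets out from 12 and 14 and comes back to the route at 17.
- 14 is silylated (TBSCl, imidazole, DMF) to (S)-tert-butyl{[4-(furan-2-yl)butan-2-yl]oxy}dimethylsilane F1.
- The furan of F1 is opened oxidatively (NBS, NaHCO3, aqueous acetone, −20 °C, then pyridine) to (2E,7S)-7-(tert-butyldimethylsilyloxy)-4-oxooct-2-enal F2.
- Hydrogenation of the conjugated C=C bond (H2, Pd/C, EtOAc) gives (7S)-7-(tert-butyldimethylsilyloxy)-4-oxooctanal F3.
- An asymmetric Nozaki–Hiyama–Kishi coupling of 12 with F3 (CrCl2, NiCl2 cat., chiral oxazoline–sulfonamide ligand, Et3N, THF) forms the same C1'–C2 bond at the aldehyde only. It gives (3R)-3-[(5E,7R,13S)-13-(tert-butyldimethylsilyloxy)-7-hydroxy-10-oxotetradec-5-en-1-yl]-5,7-dimethoxy-2-benzofuran-1(3H)-one F4.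
- Diimide (as in step 8) gives (3R)-3-[(7S,13S)-13-(tert-butyldimethylsilyloxy)-7-hydroxy-10-oxotetradecyl]-5,7-dimethoxy-2-benzofuran-1(3H)-one F5.
- HF·pyridine removes the silyl group and closes both rings under equilibrating conditions. This gives 17 together with (3R)-5,7-dimethoxy-3-{6-[(2S,5S,7S)-7-methyl-1,6-dioxaspiro[4.4]nonan-2-yl]hexyl}-2-benzofuran-1(3H)-one F6.
- The two are separated by HPLC, and the C5 epimer is re-equilibrated (PPTS, CH2Cl2) and recycled.

**2. Step 8.**
- What may go wrong: the ring C3=C4 bond, flanked by C2 and the quaternary C5, may take up diimide too slowly. The reduction would then stall before both double bonds are saturated.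
- Fallback: it sets out from 16 and comes back at 17.
- Diimide is asked only to saturate the unhindered side-chain double bond, which gives (3R)-5,7-dimethoxy-3-{6-[(2S,5R,7S)-7-methyl-1,6-dioxaspiro[4.4]non-3-en-2-yl]hexyl}-2-benzofuran-1(3H)-one F7.
- The C2–O1 bond is then no longer doubly allylic, so the ring alkene can be hydrogenated on a metal surface under buffered conditions (H2, Rh/Al2O3, K2CO3, EtOAc) to 17.

**3. Step 2.**
- What may go wrong: enantioselectivity may be eroded by uncatalysed addition of residual Grignard reagent or by the ortho bromine.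
- Fallback: it sets out from 2 and 4 and comes back at 6.
- Direct addition of 4 to 2 (THF, 0 °C) gives racemic 1-(2-bromo-3,5-dimethoxyphenyl)hept-6-en-1-ol F8.
- Dess–Martin oxidation gives 1-(2-bromo-3,5-dimethoxyphenyl)hept-6-en-1-one F9.
- Noyori-type asymmetric transfer hydrogenation (RuCl[(R,R)-TsDPEN](p-cymene), HCO2H/Et3N) sets the (R)-carbinol of 6.

Further compounds
F1 | step 7 | (S)-tert-butyl{[4-(furan-2-yl)butan-2-yl]oxy}dimethylsilane | C[C@H](O[Si](C)(C)C(C)(C)C)CCc1ccco1
F2 | step 7 | (2E,7S)-7-(tert-butyldimethylsilyloxy)-4-oxooct-2-enal | C[C@H](O[Si](C)(C)C(C)(C)C)CCC(=O)/C=C/C=O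
F3 | step 7 | (7S)-7-(tert-butyldimethylsilyloxy)-4-oxooctanal | C[C@H](O[Si](C)(C)C(C)(C)C)CCC(=O)CCC=O
F4 | step 7 | (3R)-3-[(5E,7R,13S)-13-(tert-butyldimethylsilyloxy)-7-hydroxy-10-oxotetradec-5-en-1-yl]-5,7-dimethoxy-2-benzofuran-1(3H)-one | COc1cc(OC)c2c(c1)[C@@H](CCCC/C=C/[C@H](O)CCC(=O)CC[C@H](C)O[Si](C)(C)C(C)(C)C)OC2=O
F5 | step 7 | (3R)-3-[(7S,13S)-13-(tert-butyldimethylsilyloxy)-7-hydroxy-10-oxotetradecyl]-5,7-dimethoxy-2-benzofuran-1(3H)-one | COc1cc(OC)c2c(c1)[C@@H](CCCCCC[C@H](O)CCC(=O)CC[C@H](C)O[Si](C)(C)C(C)(C)C)OC2=O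
F6 | step 7 | (3R)-5,7-dimethoxy-3-{6-[(2S,5S,7S)-7-methyl-1,6-dioxaspiro[4.4]nonan-2-yl]hexyl}-2-benzofuran-1(3H)-one | COc1cc(OC)c2c(c1)[C@@H](CCCCCC[C@H]1CC[C@]3(CC[C@H](C)O3)O1)OC2=O
F7 | step 8 | (3R)-5,7-dimethoxy-3-{6-[(2S,5R,7S)-7-methyl-1,6-dioxaspiro[4.4]non-3-en-2-yl]hexyl}-2-benzofuran-1(3H)-one | COc1cc(OC)c2c(c1)[C@@H](CCCCCC[C@H]1C=C[C@@]3(CC[C@H](C)O3)O1)OC2=O
F8 | step 2 | racemic 1-(2-bromo-3,5-dimethoxyphenyl)hept-6-en-1-ol | COc1cc(OC)c(Br)c(c1)C(O)CCCCC=C
F9 | step 2 | 1-(2-bromo-3,5-dimethoxyphenyl)hept-6-en-1-one | COc1cc(OC)c(Br)c(c1)C(=O)CCCCC=C
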